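The readings cannot tell X from Z: in the spring run at 8.00 min they stand at 5% and 8%, with a scatter of 2 percentage points on each. The two can therefore be followed as one pool, [X]+[Z], for a new flask:

| flask | X | Z | J | L | remark | time |
|---|---|---|---|---|---|---|
| winter | 8 mM | 8 mM | 32 mM | 0.40 mM | run made earlier |  |
| dusk | 32 mM | 32 mM | 32 mM | 0.40 mM | run made earlier |  |
| spring | 16 mM | 16 mM | 48 mM | 0.40 mM | run made earlier |  |
| flask | 16 mM | 16 mM | 32.0 mM | 0.40 mM |  | 8.0 min |

| run | time / min | X / % | Z / % |
|---|---|---|---|
| winter | 1.50 | 28 | 33 |
| winter | 3.00 | 20 | 19 |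
| winter | 5.00 | 22 | 17 |
| winter | 6.00 | 14 | 14 |
| winter | 8.00 | 10 | 9 |
| dusk | 0.667 | 40 | 37 |
| dusk | 1.33 | 34 | 32 |
| dusk | 2.50 | 31 | 30 |
| dusk | 4.00 | 30 | 29 |
| dusk | 8.00 | 24 | 28 |
| spring | 0.667 | 37 | 33 |
| spring | 2.00 | 23 | 24 |
| spring | 4.00 | 12 | 14 |
| spring | 6.00 | 8 | 8 |
| spring | 8.00 | 5 | 8 |

(readings scatter by 2 percentage points)

1. part of the X and Z charged together that has reacted at 8.0 min
2. excess of D over Q in the product at 8.0 min
3. excess of Z over X among what is left of the two at 8.0 min

- J is single-handed; X and Z are mirror images of each other, charged as a racemate, each of them at the stated concentration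
- what was read earlier has a scatter of 2 percentage points, one standard deviation
- steps that have been proposed: X + L <-> Z + L; J + Z -> Q; J <-> G; 2 L -> E; J + X -> D
- an excess is the difference of the two amounts in percent of their sum
- an excess is below zero if the other one leads
- the handed part of J does not stay in what it makes, so the products of the two hands are mirror images too

Each X or Z that reacts takes one J, so [J], with any G counted in it, is its charge less what the pool has lost. The pool then falls at k[J]([X]+[Z]), where k may change with time. This rate integrates in closed form: the time integral of k equals the rise of ln([J]/([X]+[Z])) divided by the difference of the two charges. With equal charges it equals the rise of the reciprocal of the pool.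

At 8.00 min the winter pool of 3.04 mM gives 0.0713 mM⁻¹, and the spring pool of 4.16 mM gives 0.0733 mM⁻¹, close although their charges differ. Dusk, with 1.28 mM of J by subtraction, is set aside. Their mean, 0.0723 mM⁻¹, is the reach: the integral of k over that time, as read off those two runs with their scatter. The flask charges a pool of 32.0 mM against 32.0 mM of J, so the equal form applies. It leaves 9.66 mM, and by this reckoning 69.8% has reacted. The reach says nothing of the hands.

The forecast reckons the same way and gives c 70% (64% to 76%), eP 12% (−3% to 45%) and eS 6% (−5% to 18%), noting that “fast racemisation by L could hide a real preference”.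

The flask gives c 66.5%, eP 25.0% and eS 0.182%.

    X + L ⇌ Z + L, rate k1*[L]*[X] forward; the back reaction follows from the equilibrium constant (k = 1090 M⁻¹ s⁻¹)
    J + Z → Q (k = 0.202 M⁻¹ s⁻¹)
    J ⇌ G (K = 1.20, k = 0.00670 s⁻¹)
    2 L → E (k = 11.9 M⁻¹ s⁻¹)
    J + X → D (k = 0.338 M⁻¹ s⁻¹)

In the flask X passes into Z with a half-life of 1.6 s, forward rate alone at the charged concentrations, short against 8.0 min. At that time X and Z stand at 16.7% and 16.8% and D at 41.6% against Q at 24.9%; the step to D has the larger rate constant, 0.338 M⁻¹ s⁻¹ against 0.202 M⁻¹ s⁻¹ for the step to Q, and the ratio of the two is the selectivity factor. Worked back from the computed conversion, the flask's own reach is 0.0621 mM⁻¹. In a neighbour flask, the same but with 54 mM of J, the reach read from the runs, 0.0723 mM⁻¹, and the unequal form give 90.6% reacted. The computed neighbour stands at 88.8%.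

The readings are calculated with made-up constants; scatter was added.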